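**Analysis of the target**

The target 24 (C24H28O3) is a 2,2-dimethyl-2H-chromene: ring A is the benzene ring, ring B the pyran, and ring C a 4-hydroxyphenyl group joined to C7 by a two-carbon chain. Ring A is pentasubstituted: C4a and C8a carry ring B, C5 a free hydroxyl, C6 a prenyl group, C7 the arylethyl chain, and only C8 bears hydrogen. There is no stereocentre; the C3=C4 double bond is cis because it lies in ring B. The sensitive groups are the two phenols, the styrene-like C3=C4 bond and the prenyl olefin. Together these rule out hydrogenolysis and strong electrophiles late in the route, and the C5 hydroxyl next to the C6 prenyl group closes to a chroman under strong acid. The difficulty is one of differentiation. O1 and the C5 oxygen sit on a resorcinol that is symmetric before ring B exists, the prenyl group must go to C6 and not to C8, and the ring C phenol must stay distinct from the C5 hydroxyl. The strategy rests on two features. First, O1–C2(CH3)2–C3=C4 is the complete skeleton of 3-methylbut-2-enal 13, oxygen included. Second, the C4a–C8a bond lies next to the oxygen-bearing C5, so it can be an aryne bond polarised by that alkoxy group.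

**Retrosynthetic reasoning**

24 to 23. The last operation frees the ring C phenol from its triflate in 23 by attack of hydroxide at sulfur. Ring C stays masked until then because a free ring C phenol would be O-alkylated and rearranged alongside the C5 hydroxyl. A triflate is chosen because this spectator must survive Lewis-acid demethylation, a short exposure to an alkyllithium, fluoride, acid, zerovalent palladium and heat, and must then leave under conditions that spare two olefins.

23 to 21. The C6–prenyl bond is cut by a [3,3] shift, which leads back through dienone 22 to the 1,1-dimethylallyl ether 21. C6 is the only open ortho position of the C5 oxygen, so the pericyclic path fixes the site that electrophilic prenylation would leave ambiguous between C6 and C8.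

21 to 18 and 20. The ether C–O bond is cut. Forward, phenol 18 is alkylated at the tertiary terminus of an allyl palladium cation generated from carbonate 20, which is made in one step from alcohol 19.

18 to 17. Phenol 18 comes from its methoxymethyl ether 17. The acid needed falls before the prenyl group is present, so no chroman can form.

17 to 12 and 13. This is the central disconnection: C8a–O1, C4a–C4 and O1–C2 are cut together. Forward, a fluoride source turns 12 into aryne 14, aldehyde 13 adds across the aryne bond to give benzoxete 15, 15 opens to ortho-quinone methide 16, and 16 closes ring B. The ring oxygen comes from 13, not from the arene, so ring A only has to present a polarised aryne bond next to one protected oxygen. This builds ring B and all its carbons in one step from a five-carbon aldehyde and needs no carbon substituent at C4a beforehand.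

12 to 11 to 6. The methoxymethyl group of 12 is removed to give 11, and 11 is traced to the symmetric 2-bromoresorcinol 6. Forward, 6 is bis-silylated (7), bromine–lithium exchange gives aryllithium 8, and one silyl group migrates from oxygen to carbon. In the resulting aryloxide 9 the two ring A oxygens differ for the first time: one is an aryloxide and is triflated (10), the other is still a silyl ether and becomes the hydroxyl of 11. The symmetry is therefore broken by the reaction that installs silicon, not by a statistical protection.

6 to 5 to 4. The two hydroxyls of 6 come from the methyl ethers of 5, and the ring C triflate of 5 from phenol 4. In 4 the ring C hydroxyl is the only free one, so its protection is unambiguous.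

4 to 2 to 1. The bromine between the two methoxy groups is cut back to hydrogen. Forward, an alkyllithium first makes the phenoxide of 2 and then removes the doubly activated proton between the methoxy groups (3), and a bromine donor gives 4. Compound 2 is the hydrogenation product of the commercial stilbene 1. Stilbene 1 is preferred to a triphenolic stilbene because its ring A oxygens are already masked and its ring C oxygen is free.

**Alternatives that were turned down**

Alternative 1: Ring A is cut at C4a–C5 and C6–C7. Ring B is already present in the pyranopyranone A2, and C5 (with a silyloxy group) and C6 (with the prenyl group) arrive as the two carbons of the siloxyalkyne A3. Forward, A3 adds across C4a and C7 of the pyranone diene, and decarboxylative cycloreversion of the bridged lactone gives the bis-silyl ether A1, one desilylation away from 24.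
- For: it is convergent, it places the C5 oxygen and the C6 prenyl group in the ring-forming step, and it needs neither a Claisen shift nor any distinction between the phenols. On endgame length and on protecting-group simplicity it is stronger than the chosen route.
- Against: the diene of A2 carries an alkoxy and an alkyl donor and A3 is an electron-rich alkyne, so the two partners are electronically mismatched. The forcing temperature this implies invites the 1,3-silyl shift of A3 to a silylketene and the thermal opening of the 2H-pyran ring of A2. A3 also needs a multistep preparation.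
- Comparison: the chosen route offers a key step between a strongly electrophilic aryne and a nucleophilic carbonyl oxygen at room temperature, with 13 as the only added building block.

Alternative 2: Ring A is cut at C4a–C8a and C5–C6. Heating cyclobutenone A5 with the same siloxyalkyne A3 should pass through a vinylketene, a [2+2] addition, a 4-electron ring opening and a 6-electron closure to give phenol A4. A4 has the free hydroxyl on the future C8a, the silyl ether on C5 and prenyl groups on C4a and C6. Dehydrogenative closure of the C4a prenyl group onto the C8a hydroxyl and desilylation would follow.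
- For: the mechanism dictates the position of every ring A substituent and differentiates the two oxygens automatically. On regiochemical certainty for ring A it is stronger than the chosen route.
- Against: A5 is a cyclobutenone with two different alkyl groups on its double bond and is hard to obtain as one regioisomer. Ring B is not formed in the key step and needs a separate oxidation on a very electron-rich arene that carries a second prenyl group. The sequence is clearly longer.
- Comparison: the chosen route closes ring B and settles the oxygen pattern in the same step.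

Alternative 3: Ring B is cut at C3=C4. A ruthenium carbene metathesis catalyst would join the C4a vinyl group of the symmetric bis-ether A7 to one of its two equivalent 1,1-dimethylallyl ethers to give chromene A6. The second ether of A6 is then the Claisen precursor for the C6 prenyl group.
- For: the ring closure is a very dependable reaction type, the substrate is symmetric, and one kind of ether serves twice. On reliability of the ring-forming step and on the number of operations after ring closure it is at least as strong as the chosen route.
- Against: A7 needs a carbon substituent introduced at C4a and converted to a vinyl group. It also needs two tertiary O-alkylations on hydroxyls flanking that substituent, which is a crowded arrangement, and the tertiary allyl ethers are prone to premature rearrangement or ionisation. Ring C still has to be distinguished.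
- Comparison: the chosen route needs no carbon at C4a before the key step and takes the whole O1–C2–C3–C4 unit from 13 in one metal-free operation. It accepts a less routine key step in exchange.

Key step: step 7

Remark: 1, 13 and 19 are taken as commercial; the ring C phenol is carried as an aryl triflate, a sulfonate protecting group that is cleaved at sulfur by hydroxide.

**Route**

Step 1
Reactants: 1 pterostilbene, (E)-4-[2-(3,5-dimethoxyphenyl)ethenyl]phenol
Product: 2 4-[2-(3,5-dimethoxyphenyl)ethyl]phenol
Conditions: H2 (1 atm), 10% Pd/C, EtOAc, rt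
Reagents that add atoms: none
Why: Catalytic hydrogenation of the stilbene double bond; the phenol and aryl ethers are inert, and the saturated chain is needed before any alkyllithium is used.

Step 2
Reactants: 2 4-[2-(3,5-dimethoxyphenyl)ethyl]phenol
Product: 4 4-[2-(4-bromo-3,5-dimethoxyphenyl)ethyl]phenol, via dilithio species 3 (not isolated)
Conditions: n-BuLi (2.3 equiv), THF, 0 °C to rt; BrCCl2CCl2Br, −78 °C to rt; aq. NH4Cl
Reagents that add atoms: 1,2-dibromo-1,1,2,2-tetrachloroethane, ClC(Cl)(Br)C(Cl)(Cl)Br
Why: Directed ortho-metalation: the first equivalent gives the lithium phenoxide, which deactivates ring C, and the second removes the proton between the two methoxy groups, the most acidic position of ring A; the perhaloethane transfers bromine to the aryllithium 3.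

Step 3
Reactants: 4 4-[2-(4-bromo-3,5-dimethoxyphenyl)ethyl]phenol
Product: 5 4-[2-(4-bromo-3,5-dimethoxyphenyl)ethyl]phenyl trifluoromethanesulfonate
Conditions: Tf2O, pyridine, CH2Cl2, 0 °C
Reagents that add atoms: trifluoromethanesulfonic anhydride, O=S(=O)(OS(=O)(=O)C(F)(F)F)C(F)(F)F
Why: O-sulfonylation of the only free hydroxyl, so ring C is protected without any selectivity question.

Step 4
Reactants: 5 4-[2-(4-bromo-3,5-dimethoxyphenyl)ethyl]phenyl trifluoromethanesulfonate
Product: 6 4-[2-(4-bromo-3,5-dihydroxyphenyl)ethyl]phenyl trifluoromethanesulfonate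
Conditions: BBr3 (3 equiv), CH2Cl2, −78 °C to rt; H2O
Reagents that add atoms: none
Why: Lewis-acid cleavage of both aryl methyl ethers by bromide attack on the O-methyl carbon of the boron complex; the aryl bromide and the aryl triflate do not react with BBr3.

Step 5
Reactants: 6 4-[2-(4-bromo-3,5-dihydroxyphenyl)ethyl]phenyl trifluoromethanesulfonate
Product: 11 3-hydroxy-2-(trimethylsilyl)-5-[2-(4-trifluoromethanesulfonyloxyphenyl)ethyl]phenyl trifluoromethanesulfonate, via bis(trimethylsilyl) ether 7 (not isolated), via aryllithium 8 (not isolated), via lithium aryloxide 9 (not isolated), via O-silyl bis(triflate) 10 (not isolated)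
Conditions: (Me3Si)2NH, THF, 65 °C, then evaporation; n-BuLi (1.05 equiv), THF, −78 °C; Tf2O, −78 °C; 1 M HCl, THF, 0 °C
Reagents that add atoms: hexamethyldisilazane, C[Si](C)(C)N[Si](C)(C)C; trifluoromethanesulfonic anhydride, O=S(=O)(OS(=O)(=O)C(F)(F)F)C(F)(F)F
Why: Bromine–lithium exchange on the oxygen-flanked bromide should outrun attack on the remote sulfonate, as it does when arynes are made from ortho-halogenoaryl triflates with n-BuLi. Aryllithium 8 then undergoes the 1,3 shift of silicon from oxygen to carbon (retro-Brook rearrangement), so in 9 one ring A oxygen is an aryloxide and is triflated while the other is still a silyl ether. Brief dilute acid removes the O-silyl group; the C–Si bond survives because the ring is deactivated by the adjacent triflate.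

Step 6
Reactants: 11 3-hydroxy-2-(trimethylsilyl)-5-[2-(4-trifluoromethanesulfonyloxyphenyl)ethyl]phenyl trifluoromethanesulfonate
Product: 12 3-(methoxymethoxy)-2-(trimethylsilyl)-5-[2-(4-trifluoromethanesulfonyloxyphenyl)ethyl]phenyl trifluoromethanesulfonate
Conditions: MOMCl, i-Pr2NEt, CH2Cl2, 0 °C to rt
Reagents that add atoms: chloromethyl methyl ether, COCCl
Why: Acetal-type O-alkylation of the phenol under a hindered amine base; the electrophile is present before the base, so the ammonium aryloxide is alkylated before silicon can move from carbon to oxygen.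

Step 7
Reactants: 12 3-(methoxymethoxy)-2-(trimethylsilyl)-5-[2-(4-trifluoromethanesulfonyloxyphenyl)ethyl]phenyl trifluoromethanesulfonate; 13 3-methylbut-2-enal
Product: 17 5-(methoxymethoxy)-2,2-dimethyl-7-[2-(4-trifluoromethanesulfonyloxyphenyl)ethyl]-2H-chromene, via aryne 14 (not isolated), via benzoxete 15 (not isolated), via ortho-quinone methide 16 (not isolated)
Conditions: CsF (3 equiv), 13 (5 equiv), MeCN, rt to 40 °C
Reagents that add atoms: none
Why: Fluoride attacks silicon and triflate leaves from the neighbouring carbon, giving aryne 14 across the future C4a–C8a bond; the ring C triflate has no ortho silicon and stays. The carbonyl oxygen of 13 adds to the aryne carbon remote from the methoxymethoxy group (future C8a), because negative charge then builds on C4a next to the inductively withdrawing oxygen-bearing C5 and because this is the flatter, more electrophilic end of the distorted aryne; the aryl anion closes on the carbonyl carbon to benzoxete 15 (polar, stepwise [2+2], four-membered ring). 15 opens by a 4-electron electrocyclic ring opening to ortho-quinone methide 16, and 16 closes ring B by a thermal disrotatory oxa-6-electron electrocyclization that forms O1–C2 and restores the aromaticity of ring A. No stereocentre is formed, since C2 carries two methyl groups. The closest known reaction type is the [2+2] addition of arynes to the carbonyl group of α,β-unsaturated aldehydes with benzoxete opening and closure to 2H-chromenes, together with distal addition of nucleophiles to 3-alkoxyarynes. The step needs regioselective addition to the aryne, which the C5 alkoxy group secures, and reaction at C=O in preference to the electron-poor C=C, which the nucleophilic carbonyl oxygen favours. The excess of 13 keeps 16 from meeting a second aryne.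

Step 8
Reactants: 17 5-(methoxymethoxy)-2,2-dimethyl-7-[2-(4-trifluoromethanesulfonyloxyphenyl)ethyl]-2H-chromene
Product: 18 2,2-dimethyl-7-[2-(4-trifluoromethanesulfonyloxyphenyl)ethyl]-2H-chromen-5-ol
Conditions: 3 M aq. HCl, MeOH, 45 °C
Reagents that add atoms: none
Why: Acid-catalysed methanolysis of the aryl methoxymethyl acetal; the aryl triflate and the chromene tolerate dilute methanolic acid, and no prenyl group is present yet that could cyclise.

Step 9
Reactants: 19 2-methylbut-3-en-2-ol
Product: 20 tert-butyl 2-methylbut-3-en-2-yl carbonate
Conditions: n-BuLi, THF, −78 to 0 °C; Boc2O, 0 °C to rt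
Reagents that add atoms: di-tert-butyl dicarbonate, CC(C)(C)OC(=O)OC(=O)OC(C)(C)C
Why: Acylation of the tertiary lithium alkoxide by the dicarbonate gives the mixed carbonate.

Step 10
Reactants: 18 2,2-dimethyl-7-[2-(4-trifluoromethanesulfonyloxyphenyl)ethyl]-2H-chromen-5-ol; 20 tert-butyl 2-methylbut-3-en-2-yl carbonate
Product: 21 2,2-dimethyl-5-(2-methylbut-3-en-2-yloxy)-7-[2-(4-trifluoromethanesulfonyloxyphenyl)ethyl]-2H-chromene
Conditions: Pd(PPh3)4 (5 mol %), THF, 4 Å MS, 0 °C to rt
Reagents that add atoms: none
Why: Tsuji–Trost O-allylation: zerovalent palladium ionises 20 to a 1,1-dimethylallyl palladium cation, and the tert-butoxide released after decarboxylation deprotonates 18. The aryloxide attacks the substituted terminus under kinetic control at low temperature and gives the tertiary ether. Oxidative addition of the unactivated aryl triflate to Pd(PPh3)4 is far slower than ionisation of a tertiary allylic carbonate at this temperature.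

Step 11
Reactants: 21 2,2-dimethyl-5-(2-methylbut-3-en-2-yloxy)-7-[2-(4-trifluoromethanesulfonyloxyphenyl)ethyl]-2H-chromene
Product: 23 4-{2-[5-hydroxy-2,2-dimethyl-6-(3-methylbut-2-enyl)-2H-chromen-7-yl]ethyl}phenyl trifluoromethanesulfonate, via cyclohexadienone 22 (not isolated)
Conditions: PhMe, 115 °C, sealed tube
Reagents that add atoms: none
Why: Aromatic Claisen rearrangement: the terminal CH2 of the 1,1-dimethylallyl ether bonds to C6, the only free ortho position, and dienone 22 tautomerises to the phenol; a shift to the substituted C4a cannot tautomerise and is reversible.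

Step 12
Reactants: 23 4-{2-[5-hydroxy-2,2-dimethyl-6-(3-methylbut-2-enyl)-2H-chromen-7-yl]ethyl}phenyl trifluoromethanesulfonate
Product: 24 7-[2-(4-hydroxyphenyl)ethyl]-2,2-dimethyl-6-(3-methylbut-2-enyl)-2H-chromen-5-ol
Conditions: Et4NOH (aq., 2.5 equiv), 1,4-dioxane, rt, argon; then aq. NH4Cl
Reagents that add atoms: none
Why: Hydroxide attacks the sulfur of the aryl triflate and expels the ring C aryloxide; both olefins and the chromene are inert to base, and argon protects the phenoxides from air.

**Compound list**

1 | pterostilbene, (E)-4-[2-(3,5-dimethoxyphenyl)ethenyl]phenol | COc1cc(/C=C/c2ccc(O)cc2)cc(OC)c1 | starting material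
2 | 4-[2-(3,5-dimethoxyphenyl)ethyl]phenol | COc1cc(CCc2ccc(O)cc2)cc(OC)c1 | intermediate
3 | lithium 4-[2-(4-lithio-3,5-dimethoxyphenyl)ethyl]phenoxide | [Li+].[O-]c1ccc(CCc2cc(OC)c([Li])c(OC)c2)cc1 | intermediate
4 | 4-[2-(4-bromo-3,5-dimethoxyphenyl)ethyl]phenol | COc1cc(CCc2ccc(O)cc2)cc(OC)c1Br | intermediate
5 | 4-[2-(4-bromo-3,5-dimethoxyphenyl)ethyl]phenyl trifluoromethanesulfonate | COc1cc(CCc2ccc(OS(=O)(=O)C(F)(F)F)cc2)cc(OC)c1Br | intermediate
6 | 4-[2-(4-bromo-3,5-dihydroxyphenyl)ethyl]phenyl trifluoromethanesulfonate | Oc1cc(CCc2ccc(OS(=O)(=O)C(F)(F)F)cc2)cc(O)c1Br | intermediate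
7 | 4-{2-[4-bromo-3,5-bis(trimethylsilyloxy)phenyl]ethyl}phenyl trifluoromethanesulfonate | C[Si](C)(C)Oc1cc(CCc2ccc(OS(=O)(=O)C(F)(F)F)cc2)cc(O[Si](C)(C)C)c1Br | intermediate
8 | 4-{2-[4-lithio-3,5-bis(trimethylsilyloxy)phenyl]ethyl}phenyl trifluoromethanesulfonate | C[Si](C)(C)Oc1cc(CCc2ccc(OS(=O)(=O)C(F)(F)F)cc2)cc(O[Si](C)(C)C)c1[Li] | intermediate
9 | lithium 2-(trimethylsilyl)-3-(trimethylsilyloxy)-5-[2-(4-trifluoromethanesulfonyloxyphenyl)ethyl]phenoxide | [Li+].[O-]c1cc(CCc2ccc(OS(=O)(=O)C(F)(F)F)cc2)cc(O[Si](C)(C)C)c1[Si](C)(C)C | intermediate
10 | 2-(trimethylsilyl)-3-(trimethylsilyloxy)-5-[2-(4-trifluoromethanesulfonyloxyphenyl)ethyl]phenyl trifluoromethanesulfonate | C[Si](C)(C)Oc1cc(CCc2ccc(OS(=O)(=O)C(F)(F)F)cc2)cc(OS(=O)(=O)C(F)(F)F)c1[Si](C)(C)C | intermediate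
11 | 3-hydroxy-2-(trimethylsilyl)-5-[2-(4-trifluoromethanesulfonyloxyphenyl)ethyl]phenyl trifluoromethanesulfonate | Oc1cc(CCc2ccc(OS(=O)(=O)C(F)(F)F)cc2)cc(OS(=O)(=O)C(F)(F)F)c1[Si](C)(C)C | intermediate
12 | 3-(methoxymethoxy)-2-(trimethylsilyl)-5-[2-(4-trifluoromethanesulfonyloxyphenyl)ethyl]phenyl trifluoromethanesulfonate | COCOc1cc(CCc2ccc(OS(=O)(=O)C(F)(F)F)cc2)cc(OS(=O)(=O)C(F)(F)F)c1[Si](C)(C)C | intermediate
13 | 3-methylbut-2-enal | CC(C)=CC=O | starting material
14 | 3-(methoxymethoxy)-5-[2-(4-trifluoromethanesulfonyloxyphenyl)ethyl]-1,2-didehydrobenzene | COCOC1=CC(CCc2ccc(OS(=O)(=O)C(F)(F)F)cc2)=CC#C1 | intermediate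
15 | 3-(methoxymethoxy)-2-(2-methylprop-1-enyl)-5-[2-(4-trifluoromethanesulfonyloxyphenyl)ethyl]-2H-benzo[b]oxete | COCOc1cc(CCc2ccc(OS(=O)(=O)C(F)(F)F)cc2)cc2OC(C=C(C)C)c12 | intermediate
16 | 5-(methoxymethoxy)-6-(3-methylbut-2-en-1-ylidene)-3-[2-(4-trifluoromethanesulfonyloxyphenyl)ethyl]cyclohexa-2,4-dien-1-one | COCOC1=CC(CCc2ccc(OS(=O)(=O)C(F)(F)F)cc2)=CC(=O)C1=CC=C(C)C | intermediate
17 | 5-(methoxymethoxy)-2,2-dimethyl-7-[2-(4-trifluoromethanesulfonyloxyphenyl)ethyl]-2H-chromene | CC1(C)C=Cc2c(OCOC)cc(CCc3ccc(OS(=O)(=O)C(F)(F)F)cc3)cc2O1 | intermediate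
18 | 2,2-dimethyl-7-[2-(4-trifluoromethanesulfonyloxyphenyl)ethyl]-2H-chromen-5-ol | CC1(C)C=Cc2c(O)cc(CCc3ccc(OS(=O)(=O)C(F)(F)F)cc3)cc2O1 | intermediate
19 | 2-methylbut-3-en-2-ol | CC(C)(O)C=C | starting material
20 | tert-butyl 2-methylbut-3-en-2-yl carbonate | CC(C)(C)OC(=O)OC(C)(C)C=C | intermediate
21 | 2,2-dimethyl-5-(2-methylbut-3-en-2-yloxy)-7-[2-(4-trifluoromethanesulfonyloxyphenyl)ethyl]-2H-chromene | C=CC(C)(C)Oc1cc(CCc2ccc(OS(=O)(=O)C(F)(F)F)cc2)cc2c1C=CC(C)(C)O2 | intermediate
22 | 2,2-dimethyl-6-(3-methylbut-2-enyl)-7-[2-(4-trifluoromethanesulfonyloxyphenyl)ethyl]-2H-chromen-5(6H)-one | O=C1C(CC=C(C)C)C(CCc2ccc(OS(=O)(=O)C(F)(F)F)cc2)=CC2=C1C=CC(C)(C)O2 | intermediate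
23 | 4-{2-[5-hydroxy-2,2-dimethyl-6-(3-methylbut-2-enyl)-2H-chromen-7-yl]ethyl}phenyl trifluoromethanesulfonate | CC(C)=CCc1c(CCc2ccc(OS(=O)(=O)C(F)(F)F)cc2)cc2c(c1O)C=CC(C)(C)O2 | intermediate
24 | 7-[2-(4-hydroxyphenyl)ethyl]-2,2-dimethyl-6-(3-methylbut-2-enyl)-2H-chromen-5-ol | CC(C)=CCc1c(CCc2ccc(O)cc2)cc2c(c1O)C=CC(C)(C)O2 | target

**Step count and risk**

Total: 12 steps. Longest linear sequence: 11 steps (steps 1 to 8 and 10 to 12, from 1); step 9 is a one-step side branch.

Least certain steps:

Step 7 (key step). The most likely failure is diversion of the aryne or of 16 before ring B closes. Possible paths are an ene reaction of the aryne with the allylic C–H bonds of 13, fluoride-induced self-condensation of 13 through its γ-protons, and capture of 16 by a second aryne. The fallback gives up the aryne and sets out from 2. Triflation (Tf2O, pyridine) gives 4-[2-(3,5-dimethoxyphenyl)ethyl]phenyl trifluoromethanesulfonate F1. BBr3 then gives the resorcinol 4-[2-(3,5-dihydroxyphenyl)ethyl]phenyl trifluoromethanesulfonate F2. Condensation of F2 with 13 (ethylenediammonium diacetate, toluene, reflux) follows the classical path of C-alkylation at the carbon between the two hydroxyls, dehydration to a quinone methide and oxa-6-electron closure. It returns to the route at 18, after removal of the isomer formed by attack at the other ring position.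

Step 5. The most likely failure is attack of n-BuLi on the ring C triflate (at sulfur, or ortho-lithiation) in competition with bromine–lithium exchange, or cleavage of an O–Si bond before the silyl shift. The fallback moves the ring C triflation behind all organolithium chemistry and sets out from 4.
- BBr3 gives 2-bromo-5-[2-(4-hydroxyphenyl)ethyl]benzene-1,3-diol F3, and hexamethyldisilazane gives its tris(trimethylsilyl) ether F4.
- n-BuLi at −78 °C triggers the same exchange and silyl shift to the lithium aryloxide F5.
- MOMCl caps F5 as the methoxymethyl ether carrying two O-silyl groups F6, and dilute acid gives 3-(methoxymethoxy)-5-[2-(4-hydroxyphenyl)ethyl]-2-(trimethylsilyl)phenol F7.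
- Double triflation of F7 (Tf2O, pyridine) returns to the route at 12.
- Its own weak point is transfer of a silyl group between aryloxide oxygens before the alkylation, which is why it is not the main route.

Step 10. The most likely failure is loss of the kinetic regiochemistry, that is isomerisation of the tertiary ether to the linear prenyl ether on prolonged contact with the allyl palladium species, or slow consumption of the catalyst by the aryl triflate. The fallback avoids palladium and sets out from 18. Copper-catalysed O-alkylation with 3-chloro-3-methylbut-1-yne (CuCl2 catalytic, DBU, MeCN, 0 °C) gives the propargyl ether 2,2-dimethyl-5-(2-methylbut-3-yn-2-yloxy)-7-[2-(4-trifluoromethanesulfonyloxyphenyl)ethyl]-2H-chromene F8. Semihydrogenation (H2, Pd/CaCO3 poisoned with Pb(OAc)2, quinoline) returns to the route at 21.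

Step 11. The most likely failure is competing ionisation of the tertiary allyl ether with loss of the side chain back to 18, or migration through C4a and onward Cope shift to C8. The fallback replaces the [3,3] shift by an ionic 1,3-shift and sets out from 18. O-Prenylation (prenyl bromide, K2CO3, acetone) gives 2,2-dimethyl-5-(3-methylbut-2-enyloxy)-7-[2-(4-trifluoromethanesulfonyloxyphenyl)ethyl]-2H-chromene F9. Treatment with magnesium silicate (MgSiO3) in toluene moves the prenyl group to the ortho position and returns to the route at 23.

**Further compounds**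

F1 | step 7 | 4-[2-(3,5-dimethoxyphenyl)ethyl]phenyl trifluoromethanesulfonate | COc1cc(CCc2ccc(OS(=O)(=O)C(F)(F)F)cc2)cc(OC)c1
F2 | step 7 | 4-[2-(3,5-dihydroxyphenyl)ethyl]phenyl trifluoromethanesulfonate | Oc1cc(O)cc(CCc2ccc(OS(=O)(=O)C(F)(F)F)cc2)c1
F3 | step 5 | 2-bromo-5-[2-(4-hydroxyphenyl)ethyl]benzene-1,3-diol | Oc1ccc(CCc2cc(O)c(Br)c(O)c2)cc1
F4 | step 5 | {2-bromo-5-[2-(4-trimethylsilyloxyphenyl)ethyl]-1,3-phenylene}bis(oxy)bis(trimethylsilane) | C[Si](C)(C)Oc1ccc(CCc2cc(O[Si](C)(C)C)c(Br)c(O[Si](C)(C)C)c2)cc1
F5 | step 5 | lithium 2-(trimethylsilyl)-3-(trimethylsilyloxy)-5-[2-(4-trimethylsilyloxyphenyl)ethyl]phenoxide | [Li+].[O-]c1cc(CCc2ccc(O[Si](C)(C)C)cc2)cc(O[Si](C)(C)C)c1[Si](C)(C)C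
F6 | step 5 | [2-(methoxymethoxy)-6-(trimethylsilyloxy)-4-[2-(4-trimethylsilyloxyphenyl)ethyl]phenyl]trimethylsilane | COCOc1cc(CCc2ccc(O[Si](C)(C)C)cc2)cc(O[Si](C)(C)C)c1[Si](C)(C)C
F7 | step 5 | 3-(methoxymethoxy)-5-[2-(4-hydroxyphenyl)ethyl]-2-(trimethylsilyl)phenol | COCOc1cc(CCc2ccc(O)cc2)cc(O)c1[Si](C)(C)C
F8 | step 10 | 2,2-dimethyl-5-(2-methylbut-3-yn-2-yloxy)-7-[2-(4-trifluoromethanesulfonyloxyphenyl)ethyl]-2H-chromene | C#CC(C)(C)Oc1cc(CCc2ccc(OS(=O)(=O)C(F)(F)F)cc2)cc2c1C=CC(C)(C)O2
F9 | step 11 | 2,2-dimethyl-5-(3-methylbut-2-enyloxy)-7-[2-(4-trifluoromethanesulfonyloxyphenyl)ethyl]-2H-chromene | CC(C)=CCOc1cc(CCc2ccc(OS(=O)(=O)C(F)(F)F)cc2)cc2c1C=CC(C)(C)O2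
A1 | alternative 1 | bis-silyl ether of the target (C5 triisopropylsilyl, ring C tert-butyldimethylsilyl) | CC(C)=CCc1c(CCc2ccc(O[Si](C)(C)C(C)(C)C)cc2)cc2c(c1O[Si](C(C)C)(C(C)C)C(C)C)C=CC(C)(C)O2
A2 | alternative 1 | 2,2-dimethyl-7-[2-(4-tert-butyldimethylsilyloxyphenyl)ethyl]-2H,5H-pyrano[4,3-b]pyran-5-one | O=C1OC(CCc2ccc(O[Si](C)(C)C(C)(C)C)cc2)=CC2=C1C=CC(C)(C)O2
A3 | alternative 1 | triisopropyl[(5-methylhex-4-en-1-yn-1-yl)oxy]silane | CC(C)=CCC#CO[Si](C(C)C)(C(C)C)C(C)C
A4 | alternative 2 | 2,4-bis(3-methylbut-2-enyl)-3-triisopropylsilyloxy-5-[2-(4-tert-butyldimethylsilyloxyphenyl)ethyl]phenol | Oc1cc(CCc2ccc(O[Si](C)(C)C(C)(C)C)cc2)c(CC=C(C)C)c(O[Si](C(C)C)(C(C)C)C(C)C)c1CC=C(C)C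
A5 | alternative 2 | 2-(3-methylbut-2-enyl)-3-[2-(4-tert-butyldimethylsilyloxyphenyl)ethyl]cyclobut-2-en-1-one | O=C1CC(CCc2ccc(O[Si](C)(C)C(C)(C)C)cc2)=C1CC=C(C)C
A6 | alternative 3 | 2,2-dimethyl-5-(2-methylbut-3-en-2-yloxy)-7-[2-(4-tert-butyldimethylsilyloxyphenyl)ethyl]-2H-chromene | C=CC(C)(C)Oc1cc(CCc2ccc(O[Si](C)(C)C(C)(C)C)cc2)cc2c1C=CC(C)(C)O2
A7 | alternative 3 | 1,3-bis(2-methylbut-3-en-2-yloxy)-2-vinyl-5-[2-(4-tert-butyldimethylsilyloxyphenyl)ethyl]benzene | C=Cc1c(OC(C)(C)C=C)cc(CCc2ccc(O[Si](C)(C)C(C)(C)C)cc2)cc1OC(C)(C)C=C
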